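Two sums hold still in this closed flask: [pre-initiator] + [initiator] + [living end], and [free monomer] + [monomer in chains] + [quenched substrate].

    free monomer + living end → monomer in chains + living end, rate k1*[living end]*[free monomer] (k1 = 6.3 M⁻¹ min⁻¹)
    free monomer + initiator → living end + monomer in chains (k2 = 0.061 M⁻¹ min⁻¹)
    pre-initiator → initiator (k3 = 0.010 min⁻¹)
    protic impurity + free monomer → quenched substrate (k4 = 0.32 M⁻¹ min⁻¹)

free monomer 0.50 M; protic impurity 0.0500 M; pre-initiator 5.0 mM; time 2.5 h

1. average number of monomer units in a chain (chains begun, living or dead) at 2.5 h
2. part of the free monomer that has reacted at 2.5 h

No step of the scheme removes a living end, so [living end] counts the chains begun and dp is [monomer in chains]/[living end]. I reckon both parts of that fraction from their ceilings. The protic impurity is the limiting reagent of its step, and its half-life by that step, with free monomer as charged, is 0.072 h, far shorter than the run of 2.5 h. I therefore let it take its 0.0500 M of free monomer early, leaving a budget of 0.450 M. That also puts c above 10.0 %, and I go no further on c. Pre-initiator is a plain first-order lag with time constant 100 min, so by 2.5 h it has released 3.88 mM. Dividing gives 116, the budget per released chain, and that is my dp.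

The forecast gives dp 127 (115 to 140), higher than mine, and c 76 % (72 % to 80 %), on this ground: “Initiation is slow and incomplete”.

The simulation gives dp 125 and c 76.6 %, both inside the forecast's ranges. In this flask at 2.50 h, monomer in chains is 74.0 % of the budget and living ends are 68.4 % of the release, so my 116 stands below the result by a factor of 1.08.

In the neighbour charged with 0.20 M of free monomer, the budget is 0.150 M and the release is unchanged, so the budget per released chain is 38.7. That neighbour computes to dp 47.3.

The constants used here are invented; no experiment stands behind them.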